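The route rests on disconnecting the bond between C2 of the dihydropyranone ring (C ring) and the ipso carbon C1′ of the 4‑hydroxyphenyl B ring. In the forward sense this bond is made by a rhodium‑catalysed enantioselective 1,4‑addition of a 4‑silyloxyphenylboronic acid to a flat, achiral 5‑silyloxy‑7‑prenyloxychromone. The C2=C3–C4=O vinylogous ester of the pyranone makes C2 the electrophilic β‑carbon, and the chiral ligand sets C2 in the same operation that brings in the whole B ring. The resulting (2S)‑flavanone is then hydroxylated at C3 anti to the new aryl group (enol silane, Rubottom oxidation) and desilylated to the (2R,3R)‑dihydroflavonol.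

Key step: step 3

Assumption: 5,7‑dihydroxychromone, prenyl bromide and 4‑(tert‑butyldimethylsilyloxy)phenylboronic acid are taken as catalogue compounds, and dimethyldioxirane (DMDO) is used as its freshly prepared, titrated acetone solution.

Step 1
Reactants: 1 5,7‑dihydroxy‑4H‑chromen‑4‑one (5,7‑dihydroxychromone); 2 1‑bromo‑3‑methylbut‑2‑ene (prenyl bromide)
Product: 3 5‑hydroxy‑7‑[(3‑methylbut‑2‑en‑1‑yl)oxy]‑4H‑chromen‑4‑one
Conditions: K2CO3 (1.1 equiv), 2 (1.05 equiv), acetone, 40 °C
Reagents that add atoms: none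
Why: Williamson etherification: the 7‑OH, para to the pyrone carbonyl, is the more acidic (vinylogous acid) phenol and should be alkylated by the allylic bromide, while the 5‑OH stays locked in its hydrogen bond to C4=O; no stereocenter is formed.

Step 2
Reactants: 3 5‑hydroxy‑7‑(prenyloxy)chromone
Product: 4 5‑[(tert‑butyldimethylsilyl)oxy]‑7‑[(3‑methylbut‑2‑en‑1‑yl)oxy]‑4H‑chromen‑4‑one
Conditions: TBSOTf (1.3 equiv), 2,6‑lutidine (2.5 equiv), CH2Cl2, 0 °C to rt
Reagents that add atoms: tert‑butyldimethylsilyl trifluoromethanesulfonate, CC(C)(C)[Si](C)(C)OS(=O)(=O)C(F)(F)F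
Why: Silylation with a silyl triflate: TBSOTf is electrophilic enough to cap the chelated peri phenol, which removes the acidic, metal‑binding 5‑OH before the rhodium step, and any carbonyl‑silylated pyrylium should revert to the chromone on aqueous work‑up.

Step 3
Reactants: 4 5‑(tert‑butyldimethylsilyloxy)‑7‑(prenyloxy)chromone; 5 [4‑[(tert‑butyldimethylsilyl)oxy]phenyl]boronic acid
Product: 6 (2S)‑5‑[(tert‑butyldimethylsilyl)oxy]‑2‑[4‑[(tert‑butyldimethylsilyl)oxy]phenyl]‑7‑[(3‑methylbut‑2‑en‑1‑yl)oxy]chroman‑4‑one
Conditions: 5 (2.5 equiv), [Rh(OH)(cod)]2 (2.5 mol %), (S)‑MeO‑F12‑BIPHEP (5.5 mol %), degassed toluene/H2O (10:1), 30–40 °C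
Reagents that add atoms: none
Why: Hayashi–Miyaura reaction: the aryl group passes from boron to a hydroxo‑rhodium(I) bisphosphine complex, the aryl–Rh species adds syn across the C2=C3 bond of the chromone with the aryl going to C2 (the β‑carbon of the C2=C3–C4=O vinylogous ester), and the resulting oxa‑π‑allyl rhodium enolate is protonated by water, which returns Rh–OH. The closest known reaction type is the rhodium‑catalysed asymmetric 1,4‑addition of arylboronic acids to chromones, which gives flavanones directly; no ring is closed in this step. The only new stereocenter, C2, is set by the chiral bisphosphine, which differentiates the two faces of the flat chromone in the insertion step; by the usual quadrant model for cyclic enones the (S)‑ligand should give the 2S product, and the antipodal ligand is the remedy should the sense be the opposite. The step needs 1,4‑ over 1,2‑selectivity and no second arylation of the product ketone, which the mild base‑free aqueous conditions and the electron‑poor ligand should secure, and it must not open the pyranone by retro‑oxa‑Michael reaction (which would racemise C2), which the absence of added base should prevent. The O5 silyl ether removes the acidic, Rh‑chelating peri‑hydroxy ketone, and the trisubstituted, unactivated prenyl alkene should be inert to aryl–Rh insertion.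

Step 4
Reactants: 6 (2S)‑bis‑TBS flavanone
Product: 9 (2R,3R)‑7‑O‑prenylaromadendrin, via TMS enol ether 7 (not isolated), via silyloxy epoxide 8 (not isolated)
Conditions: TMSOTf (1.5 equiv), Et3N (3 equiv), CH2Cl2, 0 °C; evaporation, pentane filtration; DMDO (1.05 equiv, acetone), CH2Cl2, −78 to −40 °C; then HF·pyridine, pyridine, THF, 0 °C to rt
Reagents that add atoms: dimethyldioxirane, CC1(C)OO1 (the oxygen of the 3‑OH); trimethylsilyl trifluoromethanesulfonate, C[Si](C)(C)OS(=O)(=O)C(F)(F)F (its silyl group is carried only by 7 and 8 and is lost again before 9)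
Why: Rubottom oxidation: soft enolisation should give the C3=C4 enol silane without a free enolate, so that the pyranone cannot open by E1cB and C2 keeps its configuration; the dioxirane should epoxidise this very electron‑rich double bond at −78 °C well before the prenyl alkene and from the face anti to the C2 aryl group, which sets C3 (3R, hydroxyl trans to the aryl group; the C2 descriptor changes from S to R only because of the new oxygen at C3), and fluoride then collapses the silyloxy epoxide to the α‑hydroxy ketone and frees both phenols.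

Compound list
1 | 5,7‑dihydroxy‑4H‑chromen‑4‑one (5,7‑dihydroxychromone) | O=c1ccoc2cc(O)cc(O)c12 | starting material
2 | 1‑bromo‑3‑methylbut‑2‑ene (prenyl bromide) | CC(C)=CCBr | starting material
3 | 5‑hydroxy‑7‑[(3‑methylbut‑2‑en‑1‑yl)oxy]‑4H‑chromen‑4‑one | CC(C)=CCOc1cc(O)c2c(c1)occc2=O | intermediate
4 | 5‑[(tert‑butyldimethylsilyl)oxy]‑7‑[(3‑methylbut‑2‑en‑1‑yl)oxy]‑4H‑chromen‑4‑one | CC(C)=CCOc1cc(O[Si](C)(C)C(C)(C)C)c2c(c1)occc2=O | intermediate
5 | [4‑[(tert‑butyldimethylsilyl)oxy]phenyl]boronic acid | CC(C)(C)[Si](C)(C)Oc1ccc(B(O)O)cc1 | starting material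
6 | (2S)‑5‑[(tert‑butyldimethylsilyl)oxy]‑2‑[4‑[(tert‑butyldimethylsilyl)oxy]phenyl]‑7‑[(3‑methylbut‑2‑en‑1‑yl)oxy]chroman‑4‑one | CC(C)=CCOc1cc(O[Si](C)(C)C(C)(C)C)c2c(c1)O[C@H](c1ccc(O[Si](C)(C)C(C)(C)C)cc1)CC2=O | intermediate
7 | (2S)‑5‑[(tert‑butyldimethylsilyl)oxy]‑2‑[4‑[(tert‑butyldimethylsilyl)oxy]phenyl]‑7‑(prenyloxy)‑4‑[(trimethylsilyl)oxy]‑2H‑chromene (TMS enol ether of 6) | CC(C)=CCOc1cc(O[Si](C)(C)C(C)(C)C)c2c(c1)O[C@H](c1ccc(O[Si](C)(C)C(C)(C)C)cc1)C=C2O[Si](C)(C)C | intermediate (not isolated)
8 | (2R,3R,4R)‑3,4‑epoxy‑4‑[(trimethylsilyl)oxy]chromane derived from 7, oxirane oxygen trans to the 2‑aryl group, 5‑OTBS, 4′‑OTBS and 7‑prenyloxy groups unchanged | CC(C)=CCOc1cc(O[Si](C)(C)C(C)(C)C)c2c(c1)O[C@H](c1ccc(O[Si](C)(C)C(C)(C)C)cc1)[C@H]1O[C@]12O[Si](C)(C)C | intermediate (not isolated)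
9 | (2R,3R)‑3,5‑dihydroxy‑2‑(4‑hydroxyphenyl)‑7‑[(3‑methylbut‑2‑en‑1‑yl)oxy]chroman‑4‑one (7‑prenyloxyaromadendrin) | CC(C)=CCOc1cc(O)c2c(c1)O[C@H](c1ccc(O)cc1)[C@@H](O)C2=O | target

Total step count: 4. Longest linear sequence: 4 steps (1 → 3 → 4 → 6 → 9).

Steps most likely to fail

Step 3. The carbometalation of the electron‑rich, 5,7‑dioxygenated chromone may be too slow, so that protodeboronation of the electron‑rich boronic acid and hydrolytic loss of the peri‑silyl ether outrun C–C bond formation. The fallback sets out from 4 and changes both the aryl donor and the fate of the enolate, working without water. (4‑Bromophenoxy)(tert‑butyl)dimethylsilane is converted by bromine–lithium exchange (n‑BuLi, THF, −78 °C) into [4‑(tert‑butyldimethylsilyloxy)phenyl]lithium F1 and then with ZnCl2 into [4‑(tert‑butyldimethylsilyloxy)phenyl]zinc chloride F2. F2 is added to 4 with [RhCl((S)‑binap)]2 and TMSCl in THF at 20 °C, by analogy with the rhodium‑catalysed arylzinc/chlorosilane 1,4‑additions established for 4‑quinolones and 2,3‑dihydro‑4‑pyridones. The chlorosilane activates the enone and traps the rhodium enolate, so the product should be the enol silane 7 itself. The route is rejoined at 7, at the dioxirane stage of step 4.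

Step 4. Over‑oxidation is the main concern: epoxidation of the prenyl double bond may compete with that of the enol silane, or the facial discrimination in the epoxidation may be insufficient. The fallback sets out from 6 and replaces the electrophilic epoxidation of a neutral enol ether by the hydroxylation of a metal enolate with an N‑sulfonyloxaziridine, a reagent that should leave isolated alkenes untouched at low temperature. Ketone 6 is deprotonated with NaHMDS in THF at −78 °C to the sodium enolate F3, which is treated at −78 °C with 3‑phenyl‑2‑(phenylsulfonyl)oxaziridine and quenched with NH4Cl. Attack anti to the 2‑aryl group should give (2R,3R)‑3‑hydroxy‑5‑(tert‑butyldimethylsilyloxy)‑2‑[4‑(tert‑butyldimethylsilyloxy)phenyl]‑7‑(prenyloxy)chroman‑4‑one F4. Desilylation of F4 with HF·pyridine in THF/pyridine rejoins the route at 9.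

Step 2. Silylation of the hydrogen‑bonded 5‑OH may stay incomplete, or the peri‑silyl ether may be lost from the strongly basic pyrone during isolation. The fallback sets out from 3 and postpones the O5 protection until after the C–C bond formation. The free phenol 3 is arylated with 5 under the classical, more forcing rhodium conditions (Rh(acac)(C2H4)2, (S)‑bisphosphine, dioxane/H2O, 80–100 °C), which tolerate a chelating oxygen ligand on rhodium. This should give (2S)‑5‑hydroxy‑7‑(prenyloxy)‑2‑[4‑(tert‑butyldimethylsilyloxy)phenyl]chroman‑4‑one F5. Its less strongly chelated phenol is then silylated (TBSOTf, 2,6‑lutidine, CH2Cl2, −78 °C), which rejoins the route at 6.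

Further compounds
F1 | step 3 | [4‑[(tert‑butyldimethylsilyl)oxy]phenyl]lithium | CC(C)(C)[Si](C)(C)Oc1ccc([Li])cc1
F2 | step 3 | [4‑[(tert‑butyldimethylsilyl)oxy]phenyl]zinc chloride | CC(C)(C)[Si](C)(C)Oc1ccc([Zn]Cl)cc1
F3 | step 4 | sodium enolate of 6 (sodium (2S)‑5‑(tert‑butyldimethylsilyloxy)‑2‑[4‑(tert‑butyldimethylsilyloxy)phenyl]‑7‑(prenyloxy)‑2H‑chromen‑4‑olate) | CC(C)=CCOc1cc(O[Si](C)(C)C(C)(C)C)c2c(c1)O[C@H](c1ccc(O[Si](C)(C)C(C)(C)C)cc1)C=C2[O-].[Na+]
F4 | step 4 | (2R,3R)‑3‑hydroxy‑5‑[(tert‑butyldimethylsilyl)oxy]‑2‑[4‑[(tert‑butyldimethylsilyl)oxy]phenyl]‑7‑[(3‑methylbut‑2‑en‑1‑yl)oxy]chroman‑4‑one | CC(C)=CCOc1cc(O[Si](C)(C)C(C)(C)C)c2c(c1)O[C@H](c1ccc(O[Si](C)(C)C(C)(C)C)cc1)[C@@H](O)C2=O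
F5 | step 2 | (2S)‑5‑hydroxy‑7‑[(3‑methylbut‑2‑en‑1‑yl)oxy]‑2‑[4‑[(tert‑butyldimethylsilyl)oxy]phenyl]chroman‑4‑one | CC(C)=CCOc1cc(O)c2c(c1)O[C@H](c1ccc(O[Si](C)(C)C(C)(C)C)cc1)CC2=O
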